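Count the chains first.

the same everywhere: L 22 mM; E 69 µM
- grey: J 0.29 mol%; run made earlier
- violet: J 0.65 mol%; run made earlier
- flask: J 0.43 mol%; time 80 min

- grey (time / min: D / %, L / %): 10.0: 22, 75; 20.0: 43, 58; 30.0: 59, 44; 40.0: 65, 35; 50.0: 73, 25
- violet (time / min: D / %, L / %): 10.0: 59, 42; 20.0: 80, 20; 30.0: 87, 11; 40.0: 90, 10; 50.0: 92, 6

(standard deviation of a reading: 1.5 percentage points)

* average number of monomer units in a chain (chains begun, living or dead) at 80 min
* part of the L that has reacted at 80 min

- the average divides the monomer in chains by the number of chains begun, living and dead together
- steps under discussion: J -> G; J + E -> X; L + Q -> D + Q; L + J -> Q + D; D + Q -> L + Q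
- the earlier runs do not show the number of chains; that part of a forecast is a guess

L goes into D on the living ends Q, which J begins, and E can take J away. I draw L in the flask as a curve. Its level I read from the last violet reading, 6.00 % of the charge, with a reading's scatter. Toward that level the grey run closes at 0.0320 /min and the violet run at 0.0952 /min. Between them, the flask's loading gives a pseudo-first-order constant of 0.0566 /min. So I reckon that the gap to the level halves every 12.2 min, and my estimate for 80 min puts L at 7.02 %, which makes 93.0 % reacted.

The slopes count Q up to an unknown factor. I suppose each E in the violet run took one J, which leaves that run a share of 0.517. Scaling by slope and loading gives the flask 0.465, its living share, the part of the J charged that ends as Q. The average is then conversion over share times loading, 465.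

The forecast says 320 (260 to 480) and 94 % (91 % to 96 %): “Dividing by about 69 µM of chains gives dp ≈ 300”. My average is higher than that.

The flask gives an average of 564, with 91.5 % reacted.

    J → G (k = 0.0350 /min)
    J + E → X (k = 31300 /M/min)
    L + Q → D + Q, rate k3*[Q]*[L] (k = 1580 /M/min)
    L + J → Q + D (k = 29.7 /M/min)
    D + Q → L + Q, rate k5*[Q] as long as [D] is above zero (k = 2.59 /min)

In this flask at 80 min Q stands at a share of 0.377 of the J charged, less than my 0.465, and 91.5 % over that share and the loading gives 564. The half-life of J against E as charged is 0.32 min, shorter than 1.06 min against L as charged. In the neighbour flask with L at 8.8 mM and the loadings held, the share is 0.137, and 39.0 % over share and loading gives 661.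

(The numbers in the tables were generated by integration from invented constants; scatter was added.)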